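**Small charge.** A small charge of reagent is where we start on your quick number: you expect winter, the warmest flask, to go furthest, and we lean the same way, but that does not yet give a number.

| setting | ochre | violet | grey | dawn | spring | winter | dusk |
|---|---|---|---|---|---|---|---|
| starting material | 0.050 M | 0.050 M | 0.032 M | 0.050 M | 0.050 M | 0.050 M | 0.012 M |
| reagent | 0.055 M | 0.055 M | 0.055 M | 0.0150 M | 0.0550 M | 0.0300 M | 0.0550 M |
| initiator | 4.3 mM | 13 mM | 5 mM | 20 mM | 5.0 mM | 5.0 mM | 5.0 mM |
| temperature | −25 °C | 8 °C | −25 °C | 0 °C | 0 °C | 20 °C | −40 °C |
| remark | run made earlier | run made earlier | run made earlier |  |  |  |  |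
| time |  |  |  | 40 h | 40 h | 40 h | 40 h |

- ochre (time / h: product / %, starting material / %): 15.0: 1.0, 99.3; 30.0: 1.9, 99.3; 40.0: 0.2, 98.7; 48.0: 2.0, 98.8; 72.0: 3.8, 97.4; 96.0: 5.4, 96.7
- violet (time / h: product / %, starting material / %): 2.50: 19.7, 79.4; 3.00: 24.1, 79.2; 5.00: 34.9, 66.0; 8.00: 50.4, 49.9; 12.0: 63.3, 35.2; 20.0: 82.1, 16.1; 30.0: 93.7, 6.4
- grey (time / h: product / %, starting material / %): 8.00: 1.1, 100.2; 30.0: 1.3, 97.7; 40.0: 2.3, 97.3; 72.0: 3.3, 96.0; 96.0: 3.6, 94.6

(scatter of a reading: 1 percentage point)

- in percentages every species weighs as the starting material in it: one ended chains B counts as two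
- on the list of suspects stand: 2 initiating radical -> ended chains A; 2 chain carrier -> ended chains B; reagent + chain carrier -> product + initiating radical; starting material + initiating radical -> chain carrier; initiator -> 2 initiating radical

- the flasks by amount of product, in percent of the starting material charged, highest first, at 40 h (dawn / spring / winter / dusk)
- the amount of product, in percent of the starting material charged of the flask you put first, at 40 h
- the amount of product, in percent of the starting material charged of the flask you put last, at 40 h

**The ceiling.** On the list of suspects, reagent and chain carrier give product one for one, so reagent is the limiting reagent in winter and dawn, whose reagent charges fall short of their starting material. In winter that quotient is 60.0%, and we call it the reagent ceiling, reagent charged over starting material charged, the most product, in percent of the starting material charged, that the charge can pay for.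

**Reaching it.** Let k be the first-order constant of the loss of starting material; violet reads 0.0869 h⁻¹ at 8.00 h and 0.0916 h⁻¹ at 30.0 h, so in violet the falling reagent did not visibly slow it. Winter has less initiator than violet, yet even if k fell in direct proportion to initiator, with reagent as harmless as in violet and product following the loss of starting material as it does there, this estimate puts winter at its ceiling in 27.4 h, sooner than 40 h, and winter is also warmer than violet. So we commit to the ceiling for winter. Spring's quotient is 110%, which caps nothing, so spring is a question of rate, and there, as for dusk, we have no reckoning of our own.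

**The forecast.** The forecast gives winter > spring > dawn > dusk, with 59% on top and 0.15% at the bottom, and says of winter: “reagent runs out, capping product at about 60%”.

**The flask.** The order comes out as winter > spring > dawn > dusk, with 60.0% on top and 0.139% at the bottom.

    2 initiating radical → ended chains A (k = 2.00 × 10⁸ M⁻¹ s⁻¹, Ea = 11.0 kJ mol⁻¹)
    2 chain carrier → ended chains B (k = 4.60 × 10⁷ M⁻¹ s⁻¹, Ea = 11.0 kJ mol⁻¹)
    reagent + chain carrier → product + initiating radical (k = 6.03 × 10⁶ M⁻¹ h⁻¹, Ea = 38.0 kJ mol⁻¹)
    starting material + initiating radical → chain carrier (k = 8.46 × 10⁶ M⁻¹ h⁻¹, Ea = 38.0 kJ mol⁻¹)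
    initiator → 2 initiating radical (k = 9.36 × 10⁻⁴ h⁻¹, Ea = 105 kJ mol⁻¹)
    (constants at 0 °C)

Winter's reagent was down to 0.0876% of its charge at 20.0 h, when product already stood at 59.9% against the ceiling of 60.0%. Dawn's ceiling is 30.0%, and dawn stands beneath it at 27.5% after 40.0 h, with 8.46% of its reagent left.

The readings are calculated from invented constants; noise was put on by code.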